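The furan O1–C2 bond is cut to open the chain ring A–C3–C2–ring B, and C2 is taken back to the aryl ketone of ring B. C3, which carries the methyl group and is bonded to C3a of ring A, is then benzylic and α to a carbonyl, so its configuration is mobile. A ketoreductase uses this mobility: it reduces one ketone enantiomer on one carbonyl face while the other racemises, fixing C3 (S) and C2 (R, later inverted) in a single operation. The substrate is the racemic bis-MOM 1,2-diarylpropan-1-one made by palladium-catalysed enolate arylation. Non-acidic MOM removal and an inverting Mitsunobu closure of the ring A phenol onto C2 give the trans (2S,3S) dihydrobenzofuran.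

Key step: step 7

Remarks on the chemistry (assumptions):
- 3-Hydroxy-4,5-dimethoxybenzaldehyde, 5-(ethylsulfonyl)-1-phenyl-1H-tetrazole and ketoreductase screening panels are taken as purchasable.
- Benzofuran C2 and C3 correspond to C1 and C2 of the open-chain propanol. The target is (2S,3S), trans.
- Both phenols are carried as MOM ethers, the small, base-stable group that tolerates the enolate arylation and crowds the enzyme pocket least. They are removed with a bipyridyl-buffered silyl triflate and not with protic acid, so that the carbinol on the electron-rich ring B is not ionised before ring closure.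
- NADPH is recycled with i-PrOH, which tolerates the pH of 9.5–10 chosen to keep C3 racemising.

Step 1
Reactants: 1 5-bromovanillin (3-bromo-4-hydroxy-5-methoxybenzaldehyde)
Product: 2 3-bromo-5-methoxy-4-(methoxymethoxy)benzaldehyde
Conditions: MOMCl, i-Pr2NEt, CH2Cl2, 0 °C to rt
Reagents that add atoms: chloromethyl methyl ether (MOMCl), COCCl
Why: O-alkylation of the acidic, para-formyl phenol with the chloromethyl ether under amine base (Williamson-type acetal formation) should be clean and creates no stereocentre.

Step 2
Reactants: 2 3-bromo-5-methoxy-4-(methoxymethoxy)benzaldehyde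
Product: 3 1-bromo-3-methoxy-2-(methoxymethoxy)-5-[(E)-prop-1-enyl]benzene
Conditions: 5-(ethylsulfonyl)-1-phenyl-1H-tetrazole, KN(SiMe3)2 (KHMDS), DME, −60 °C to rt
Reagents that add atoms: 5-(ethylsulfonyl)-1-phenyl-1H-tetrazole, CCS(=O)(=O)c1nnnn1-c1ccccc1
Why: Julia–Kocienski olefination of an aryl aldehyde with a phenyltetrazolyl sulfone and a potassium base in DME should favour the E alkene through addition, Smiles rearrangement and anti elimination, while the aryl bromide and the MOM ether are inert at this temperature.

Step 3
Reactants: 4 3-hydroxy-4,5-dimethoxybenzaldehyde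
Product: 5 3,4-dimethoxy-5-(methoxymethoxy)benzaldehyde
Conditions: MOMCl, i-Pr2NEt, CH2Cl2, 0 °C to rt
Reagents that add atoms: chloromethyl methyl ether (MOMCl), COCCl
Why: The same phenol O-alkylation as in step 1 masks the ring B phenol against the Grignard reagent and the alkoxide base used later.

Step 4
Reactants: 5 3,4-dimethoxy-5-(methoxymethoxy)benzaldehyde
Product: 6 racemic 1-[3,4-dimethoxy-5-(methoxymethoxy)phenyl]propan-1-ol
Conditions: EtMgBr, THF, 0 °C; then H2O/aq. NH4Cl
Reagents that add atoms: ethylmagnesium bromide, CC[Mg]Br
Why: Grignard 1,2-addition to the aldehyde gives the benzylic carbinol, whose stereocentre is racemic and is erased in the next step.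

Step 5
Reactants: 6 racemic 1-[3,4-dimethoxy-5-(methoxymethoxy)phenyl]propan-1-ol
Product: 7 1-[3,4-dimethoxy-5-(methoxymethoxy)phenyl]propan-1-one
Conditions: Dess–Martin periodinane, CH2Cl2, rt
Reagents that add atoms: none
Why: Dess–Martin oxidation of a secondary benzylic alcohol to the aryl ketone is mild enough to leave the aryl MOM ether and the electron-rich ring untouched.

Step 6
Reactants: 7 1-[3,4-dimethoxy-5-(methoxymethoxy)phenyl]propan-1-one; 3 1-bromo-3-methoxy-2-(methoxymethoxy)-5-[(E)-prop-1-enyl]benzene
Product: 8 racemic 1-[3,4-dimethoxy-5-(methoxymethoxy)phenyl]-2-{3-methoxy-2-(methoxymethoxy)-5-[(E)-prop-1-enyl]phenyl}propan-1-one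
Conditions: Pd2(dba)3 (cat.), P(t-Bu)3 (cat.), NaOt-Bu, THF, 60 °C
Reagents that add atoms: none
Why: Palladium-catalysed ketone α-arylation (oxidative addition of zerovalent palladium into the C–Br bond, enolate binding, C–C reductive elimination driven by the bulky electron-rich phosphine) should stop at mono-arylation because the product enolate is fully substituted; the MOM ethers are stable, the conjugated E-propenyl group is the resting point of any Pd–H isomerisation, and the new stereocentre is formed racemic, as intended.

Step 7
Reactants: 8 racemic 1-[3,4-dimethoxy-5-(methoxymethoxy)phenyl]-2-{3-methoxy-2-(methoxymethoxy)-5-[(E)-prop-1-enyl]phenyl}propan-1-one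
Product: 9 (1R,2S)-1-[3,4-dimethoxy-5-(methoxymethoxy)phenyl]-2-{3-methoxy-2-(methoxymethoxy)-5-[(E)-prop-1-enyl]phenyl}propan-1-ol
Conditions: ketoreductase (panel hit selective for the (S)-ketone and the Si face), NADP+ (cat.), i-PrOH, borate buffer pH 9.5–10, DMSO cosolvent, 40 °C
Reagents that add atoms: none
Why: In this dynamic reductive kinetic resolution the enzyme binds the (S)-configured ketone and passes the C4 hydride of NADPH to the Si face of the C1 carbonyl while an active-site acid protonates the oxygen, and i-PrOH regenerates NADPH on the same enzyme. The closest known reaction type is the alcohol dehydrogenase or ketoreductase dynamic reductive kinetic resolution of α-aryl (benzyl) ketones and α-substituted β-keto esters, together with the reduction of ketones flanked by two bulky groups by engineered ketoreductases; both demands meet in this substrate, so a panel screen and possibly rounds of directed evolution are expected. No ring is closed. C1 (later C2 of the benzofuran) should be set R by the enzyme's control of the hydride face, and C2 (later C3) should be set S by the enzyme's preference for one ketone enantiomer, the (R)-ketone being returned to the pool through the enol(ate). The step needs enantiomer and face discrimination with racemisation faster than reduction of the slow enantiomer; the substrate secures the racemisation because its C2–H is both benzylic to ring A and α to the ring B aryl ketone, helped by pH 9.5–10, DMSO and 40 °C, whereas the product carbinol has no such acidic hydrogen and cannot epimerise. Enzyme control is required because the (1R,2S) alcohol is the anti-Felkin diastereomer that hydride reagents disfavour.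

Step 8
Reactants: 9 (1R,2S)-1-[3,4-dimethoxy-5-(methoxymethoxy)phenyl]-2-{3-methoxy-2-(methoxymethoxy)-5-[(E)-prop-1-enyl]phenyl}propan-1-ol
Product: 11 5-[(1R,2S)-1-hydroxy-2-{2-hydroxy-3-methoxy-5-[(E)-prop-1-enyl]phenyl}propyl]-2,3-dimethoxyphenol, via tris(trimethylsilyl) ether 10 (not isolated)
Conditions: TMSOTf, 2,2'-bipyridyl, MeCN, 0 °C to rt; then H2O, rt
Reagents that add atoms: none
Why: Silyl triflate/2,2'-bipyridyl cleavage of aromatic MOM ethers (each acetal is activated by the bipyridyl-buffered silyl triflate, the phenol emerges as its trimethylsilyl ether and water then hydrolyses it together with the transiently silylated carbinol) should free both phenols without protic acid, so the C1 carbinol on the trioxygenated ring B is not ionised and both stereocentres are kept.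

Step 9
Reactants: 11 5-[(1R,2S)-1-hydroxy-2-{2-hydroxy-3-methoxy-5-[(E)-prop-1-enyl]phenyl}propyl]-2,3-dimethoxyphenol
Product: 12 (2S,3S)-2-(3-hydroxy-4,5-dimethoxyphenyl)-7-methoxy-3-methyl-5-[(E)-prop-1-enyl]-2,3-dihydro-1-benzofuran (target)
Conditions: PPh3, DIAD, THF, 0 °C to rt
Reagents that add atoms: none
Why: Mitsunobu cycloetherification should activate the C1 carbinol as its alkoxyphosphonium ion, which the ring A phenoxide displaces in a 5-exo-tet closure with inversion (1R to 2S, C3 untouched, trans ring); the ring B phenol is meta to the carbinol and cannot cyclise, and any leakage through a benzylic ion pair should converge on the same trans isomer.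

Compound list
1 | 5-bromovanillin (3-bromo-4-hydroxy-5-methoxybenzaldehyde) | O=Cc1cc(Br)c(O)c(OC)c1 | starting material
2 | 3-bromo-5-methoxy-4-(methoxymethoxy)benzaldehyde | O=Cc1cc(Br)c(OCOC)c(OC)c1 | intermediate
3 | 1-bromo-3-methoxy-2-(methoxymethoxy)-5-[(E)-prop-1-enyl]benzene | C/C=C/c1cc(Br)c(OCOC)c(OC)c1 | intermediate
4 | 3-hydroxy-4,5-dimethoxybenzaldehyde | O=Cc1cc(O)c(OC)c(OC)c1 | starting material
5 | 3,4-dimethoxy-5-(methoxymethoxy)benzaldehyde | O=Cc1cc(OCOC)c(OC)c(OC)c1 | intermediate
6 | racemic 1-[3,4-dimethoxy-5-(methoxymethoxy)phenyl]propan-1-ol | CCC(O)c1cc(OCOC)c(OC)c(OC)c1 | intermediate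
7 | 1-[3,4-dimethoxy-5-(methoxymethoxy)phenyl]propan-1-one | CCC(=O)c1cc(OCOC)c(OC)c(OC)c1 | intermediate
8 | racemic 1-[3,4-dimethoxy-5-(methoxymethoxy)phenyl]-2-{3-methoxy-2-(methoxymethoxy)-5-[(E)-prop-1-enyl]phenyl}propan-1-one | C/C=C/c1cc(OC)c(OCOC)c(c1)C(C)C(=O)c1cc(OCOC)c(OC)c(OC)c1 | intermediate
9 | (1R,2S)-1-[3,4-dimethoxy-5-(methoxymethoxy)phenyl]-2-{3-methoxy-2-(methoxymethoxy)-5-[(E)-prop-1-enyl]phenyl}propan-1-ol | C/C=C/c1cc(OC)c(OCOC)c(c1)[C@H](C)[C@H](c1cc(OCOC)c(OC)c(OC)c1)O | intermediate
10 | (1R,2S)-tris(trimethylsilyl) ether: both phenol oxygens and the C1 oxygen of compound 11 carry SiMe3 | C/C=C/c1cc(OC)c(O[Si](C)(C)C)c(c1)[C@H](C)[C@H](c1cc(O[Si](C)(C)C)c(OC)c(OC)c1)O[Si](C)(C)C | intermediate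
11 | 5-[(1R,2S)-1-hydroxy-2-{2-hydroxy-3-methoxy-5-[(E)-prop-1-enyl]phenyl}propyl]-2,3-dimethoxyphenol | C/C=C/c1cc(OC)c(O)c(c1)[C@H](C)[C@H](c1cc(O)c(OC)c(OC)c1)O | intermediate
12 | (2S,3S)-2-(3-hydroxy-4,5-dimethoxyphenyl)-7-methoxy-3-methyl-5-[(E)-prop-1-enyl]-2,3-dihydro-1-benzofuran | C/C=C/c1cc(OC)c2c(c1)[C@H](C)[C@@H](c1cc(O)c(OC)c(OC)c1)O2 | target

Total step count: 9.
Longest linear sequence: 7 steps (steps 3, 4, 5, 6, 7, 8 and 9, from compound 4).

Steps most likely to fail

1. Step 7. No panel enzyme may accept a ketone flanked by two bulky aryl-bearing groups. Enolisation at C3 may also be slower than reduction, so that the process stalls as a plain kinetic resolution with eroded diastereomer purity. The fallback sets out from 8 and replaces the enzyme by a ruthenium transfer hydrogenation with dynamic kinetic resolution (RuCl(p-cymene)[(S,S)-TsDPEN], HCO2H/Et3N, DMF, 40 °C). The amine racemises C3, and the catalyst enantiomer that reduces the (S)-ketone is used; by Felkin-type matching this is expected to be (S,S). The product should be (1S,2S)-1-[3,4-dimethoxy-5-(methoxymethoxy)phenyl]-2-{3-methoxy-2-(methoxymethoxy)-5-[(E)-prop-1-enyl]phenyl}propan-1-ol F1, which has C3 correct and the carbinol epimeric to 9. Because an inverting closure would now give the cis ring, F1 is treated with HCl in aqueous THF. Both MOM groups hydrolyse to 5-[(1S,2S)-1-hydroxy-2-{2-hydroxy-3-methoxy-5-[(E)-prop-1-enyl]phenyl}propyl]-2,3-dimethoxyphenol F2. The ring B benzylic cation of F2 is then trapped by the ring A phenol anti to the C3 methyl group, under conditions that also equilibrate toward trans. The fallback returns to the route at 12.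

2. Step 9. The activated carbinol may lose the C3 hydrogen to give a stilbene, or the free ring B phenol may be alkylated intermolecularly, instead of the five-membered closure. The fallback sets out from 11 and closes the ring by ionisation instead of displacement: catalytic p-TsOH (or a sulfonic acid resin) in CH2Cl2 at 0 °C generates the ring B benzylic cation, which the ring A phenol captures. The trans isomer is expected because the aryl group settles anti to the C3 methyl and a cis ether can re-ionise. The fallback returns at 12 and no new compound arises (F0).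

3. Step 6. Oxidative addition and enolate coupling at the ortho-alkoxy bromide may be slow, leaving room for hydrodebromination or Heck arylation of the propenyl group. The fallback reverses the polarity of the same C–C bond. Ketone 7 is brominated through its lithium enolate (LiN(SiMe3)2, THF, −78 °C; then NBS) to racemic 2-bromo-1-[3,4-dimethoxy-5-(methoxymethoxy)phenyl]propan-1-one F3. Bromide 3 is converted (n-BuLi, THF, −78 °C; then ZnCl2) into {3-methoxy-2-(methoxymethoxy)-5-[(E)-prop-1-enyl]phenyl}zinc chloride F4. A nickel-catalysed Negishi arylation of the secondary α-bromoketone (NiCl2·glyme, achiral bipyridine or pybox ligand, DME/THF, −20 °C to rt) joins F3 and F4 and returns to the route at 8.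

Further compounds
F1 | step 7 | (1S,2S)-1-[3,4-dimethoxy-5-(methoxymethoxy)phenyl]-2-{3-methoxy-2-(methoxymethoxy)-5-[(E)-prop-1-enyl]phenyl}propan-1-ol | C/C=C/c1cc(OC)c(OCOC)c(c1)[C@H](C)[C@@H](c1cc(OCOC)c(OC)c(OC)c1)O
F2 | step 7 | 5-[(1S,2S)-1-hydroxy-2-{2-hydroxy-3-methoxy-5-[(E)-prop-1-enyl]phenyl}propyl]-2,3-dimethoxyphenol | C/C=C/c1cc(OC)c(O)c(c1)[C@H](C)[C@@H](c1cc(O)c(OC)c(OC)c1)O
F0 | step 9 | none | none
F3 | step 6 | racemic 2-bromo-1-[3,4-dimethoxy-5-(methoxymethoxy)phenyl]propan-1-one | CC(Br)C(=O)c1cc(OCOC)c(OC)c(OC)c1
F4 | step 6 | {3-methoxy-2-(methoxymethoxy)-5-[(E)-prop-1-enyl]phenyl}zinc chloride | C/C=C/c1cc(OC)c(OCOC)c(c1)[Zn]Cl
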